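**Retrosynthetic overview**

1. The route ends with hydrogenolysis of three benzyl ethers. Before that the oxolane ring is closed last, at its C3–C4 bond, by Cp2TiCl-mediated epoxide opening and 5-exo radical cyclisation of an epoxy cinnamyl ether; that ether is cut at O–CH2 into an (S)-aryl epoxy carbinol (from O-benzylisovanillin) and a cinnamyl bromide.
2. The cinnamyl bromide is grown from the C6 bromide of a trans-2-aryl-3-(hydroxymethyl)-2,3-dihydrobenzofuran (benzylation, Heck coupling, reduction, bromination).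
3. The dihydrofuran ring of the benzofuran is closed first, at O1–C2: Me3SiBr ionises the benzylic carbinol of a 1-aryl-2-(4-bromo-2,6-dimethoxyphenyl)propane-1,3-diol, and an ortho-methoxy oxygen captures the cation and gives up its methyl group.
4. The diol comes from an Evans syn-aldol of a (4-bromo-2,6-dimethoxyphenyl)acetyl oxazolidinone with O-benzylvanillin, then LiBH4; the arylacetic acid comes from 4-bromo-2,6-difluorobenzaldehyde (double SNAr, one-carbon homologation).
5. Feature used: benzofuran C3a, which carries C3, lies between two oxygenated carbons, C7a (O1) and C4 (OMe). A symmetric 2,6-dimethoxyaryl ring therefore offers two equivalent oxygens to C2, a benzylic carbon with a para oxygen that ionises easily.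

Key step: step 8

Remark: the usual Evans syn facial sense is assumed for the hindered 2,6-dimethoxyarylacetyl imide; the carbinol configuration it sets is in any case erased in step 8.

**Route**

Step 1
Reactants: 1 4-bromo-2,6-difluorobenzaldehyde
Product: 3 4-bromo-2,6-dimethoxybenzaldehyde, via 4-bromo-2-fluoro-6-methoxybenzaldehyde 2 (not isolated)
Conditions: NaOMe (3 equiv), MeOH, reflux
Reagents that add atoms: sodium methoxide (NaOMe), [Na+].[O-]C
Why: Both fluorides are ortho to the formyl group and should be displaced one after the other by nucleophilic aromatic substitution (SNAr), fluoride leaving far faster than the para bromide, which is kept.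

Step 2
Reactants: 3 4-bromo-2,6-dimethoxybenzaldehyde
Product: 4 5-bromo-1,3-dimethoxy-2-(2-methoxyethenyl)benzene (E/Z mixture)
Conditions: MeOCH2PPh3Cl, KOtBu, THF, 0 °C → rt
Reagents that add atoms: (methoxymethyl)triphenylphosphonium chloride, COC[P+](c1ccccc1)(c1ccccc1)c1ccccc1.[Cl-]
Why: Wittig methoxymethylenation of a non-enolisable aromatic aldehyde adds the one-carbon unit as an enol ether whose geometry is of no consequence.

Step 3
Reactants: 4 5-bromo-1,3-dimethoxy-2-(2-methoxyethenyl)benzene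
Product: 5 (4-bromo-2,6-dimethoxyphenyl)acetaldehyde
Conditions: 2 M HCl, THF, 40 °C
Reagents that add atoms: water, O
Why: Acid-catalysed enol ether hydrolysis should release the homologous arylacetaldehyde, which is used at once.

Step 4
Reactants: 5 (4-bromo-2,6-dimethoxyphenyl)acetaldehyde
Product: 6 (4-bromo-2,6-dimethoxyphenyl)acetic acid
Conditions: NaClO2, NaH2PO4, 2-methyl-2-butene (excess), t-BuOH/H2O, 0 °C → rt
Reagents that add atoms: sodium chlorite (NaClO2), [Na+].[O-]Cl=O
Why: Pinnick oxidation converts the aldehyde into the acid, the alkene scavenger removing HOCl before it can chlorinate the electron-rich arene.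

Step 5
Reactants: 6 (4-bromo-2,6-dimethoxyphenyl)acetic acid; 7 (S)-4-benzyl-1,3-oxazolidin-2-one
Product: 9 (4S)-4-benzyl-3-[(4-bromo-2,6-dimethoxyphenyl)acetyl]-1,3-oxazolidin-2-one, via mixed pivalic anhydride 8 (not isolated)
Conditions: t-BuCOCl, Et3N, THF, −20 °C; then 7, LiCl, −20 °C → rt
Reagents that add atoms: none
Why: N-Acylation of the oxazolidinone through a mixed pivalic anhydride is standard, the nucleophile attacking the less hindered arylacetyl carbonyl.

Step 6
Reactants: 9 (4S)-4-benzyl-3-[(4-bromo-2,6-dimethoxyphenyl)acetyl]-1,3-oxazolidin-2-one; 10 4-(benzyloxy)-3-methoxybenzaldehyde (O-benzylvanillin)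
Product: 12 (4S)-4-benzyl-3-[(2S,3S)-3-[4-(benzyloxy)-3-methoxyphenyl]-2-(4-bromo-2,6-dimethoxyphenyl)-3-hydroxypropanoyl]-1,3-oxazolidin-2-one, via Z-dibutylboron enolate 11 (not isolated)
Conditions: Bu2BOTf, i-Pr2NEt, CH2Cl2, 0 °C; 10, −78 → 0 °C; then pH 7 buffer, MeOH, 30% H2O2, 0 °C
Reagents that add atoms: none
Why: Evans boron aldol, in which the Z-enolate should add through a Zimmerman–Traxler chair on the face away from the auxiliary benzyl group, setting the (2S) aryl-bearing centre (benzofuran C3 of the target) and the syn (3S) carbinol.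

Step 7
Reactants: 12 the syn-aldol imide
Product: 13 (1S,2R)-1-[4-(benzyloxy)-3-methoxyphenyl]-2-(4-bromo-2,6-dimethoxyphenyl)propane-1,3-diol
Conditions: LiBH4, MeOH (1 equiv), THF, 0 °C
Reagents that add atoms: none
Why: Reductive cleavage of the N-acyl oxazolidinone with LiBH4 gives the primary alcohol and returns the auxiliary without touching the aryl bromide or either stereocentre.

Step 8
Reactants: 13 (1S,2R)-1-[4-(benzyloxy)-3-methoxyphenyl]-2-(4-bromo-2,6-dimethoxyphenyl)propane-1,3-diol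
Product: 16 [(2S,3R)-2-[4-(benzyloxy)-3-methoxyphenyl]-6-bromo-4-methoxy-2,3-dihydro-1-benzofuran-3-yl]methanol (trans), via benzylic bromide trimethylsilyl ether 14 (not isolated), via cyclised trimethylsilyl ether 15 (not isolated)
Conditions: Me3SiBr (3 equiv), CH2Cl2 (0.02 M), −40 → 0 °C; then K2CO3, MeOH, rt
Reagents that add atoms: none
Why: Me3SiBr silylates both hydroxyls and exchanges the benzylic silyl ether for bromide, which ionises to a cation stabilised by the para-benzyloxy group; an ortho-methoxy oxygen of the neighbouring aryl ring attacks it and bromide then removes the methyl group from the resulting aryl methyl oxonium ion as MeBr. The closest known reaction type is the demethylative cyclisation of benzylic cations bearing an ortho-methoxyaryl neighbour to dihydrobenzofurans. The dihydrofuran ring (O1–C2 bond) closes 5-exo-trig onto the trigonal cationic carbon. The new centre C2 is controlled by C3: the aryl group should take the face anti to the C3 CH2OSiMe3 group, the closure is reversible under the acidic conditions so the trans ring is also the thermodynamic product, and because the cation is planar both C1 epimers of 13 converge. The step needs exactly one demethylation and no choice between the two methoxy groups: rotation of the symmetric aryl ring interchanges them, and only the oxygen that has become an oxonium ion is activated toward bromide, the other aryl methyl ethers being inert to Me3SiBr at this temperature. The primary hydroxyl is only masked as its trimethylsilyl ether, which the methanolic work-up removes.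

Step 9
Reactants: 16 [(2S,3R)-2-[4-(benzyloxy)-3-methoxyphenyl]-6-bromo-4-methoxy-2,3-dihydro-1-benzofuran-3-yl]methanol
Product: 17 (2S,3R)-2-[4-(benzyloxy)-3-methoxyphenyl]-3-[(benzyloxy)methyl]-6-bromo-4-methoxy-2,3-dihydro-1-benzofuran
Conditions: NaH, BnBr, n-Bu4NI (cat.), THF/DMF, 0 °C → rt
Reagents that add atoms: benzyl bromide, BrCc1ccccc1
Why: Williamson etherification of the primary alkoxide, in which the excess reagent would also re-benzylate any phenol formed by loss of the para-benzyl group in step 8.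

Step 10
Reactants: 17 (2S,3R)-2-[4-(benzyloxy)-3-methoxyphenyl]-3-[(benzyloxy)methyl]-6-bromo-4-methoxy-2,3-dihydro-1-benzofuran
Product: 18 methyl (2E)-3-{(2S,3R)-2-[4-(benzyloxy)-3-methoxyphenyl]-3-[(benzyloxy)methyl]-4-methoxy-2,3-dihydro-1-benzofuran-6-yl}prop-2-enoate
Conditions: methyl acrylate, Pd(OAc)2 (5 mol%), P(o-tol)3, Et3N, DMF, 100 °C
Reagents that add atoms: methyl acrylate, C=CC(=O)OC
Why: Mizoroki–Heck coupling, in which oxidative addition of the unhindered aryl bromide to zerovalent palladium, syn insertion and syn β-hydride elimination should give the E-cinnamate.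

Step 11
Reactants: 18 the methyl E-cinnamate
Product: 19 (2E)-3-{(2S,3R)-2-[4-(benzyloxy)-3-methoxyphenyl]-3-[(benzyloxy)methyl]-4-methoxy-2,3-dihydro-1-benzofuran-6-yl}prop-2-en-1-ol
Conditions: i-Bu2AlH (2.5 equiv), CH2Cl2, −78 °C; aq. KNaC4H4O6
Reagents that add atoms: none
Why: 1,2-Reduction of the enoate by i-Bu2AlH gives the allylic alcohol and leaves the ethers and the dihydrobenzofuran alone.

Step 12
Reactants: 19 the E-allylic alcohol
Product: 20 (2S,3R)-2-[4-(benzyloxy)-3-methoxyphenyl]-3-[(benzyloxy)methyl]-6-[(1E)-3-bromoprop-1-en-1-yl]-4-methoxy-2,3-dihydro-1-benzofuran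
Conditions: CBr4, PPh3, CH2Cl2, 0 °C
Reagents that add atoms: carbon tetrabromide, BrC(Br)(Br)Br
Why: Appel bromination converts the allylic alcohol into the bromide under neutral conditions that spare the acid-labile 2-aryl dihydrobenzofuran.

Step 13
Reactants: 21 3-(benzyloxy)-4-methoxybenzaldehyde (O-benzylisovanillin)
Product: 22 rac-1-[3-(benzyloxy)-4-methoxyphenyl]prop-2-en-1-ol
Conditions: CH2=CHMgBr, THF, 0 °C; aq. NH4Cl
Reagents that add atoms: vinylmagnesium bromide (CH2=CHMgBr), C=C[Mg]Br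
Why: Grignard addition of the vinyl nucleophile to the aldehyde gives the racemic aryl vinyl carbinol.

Step 14
Reactants: 22 rac-1-[3-(benzyloxy)-4-methoxyphenyl]prop-2-en-1-ol
Product: 23 (S)-[3-(benzyloxy)-4-methoxyphenyl][(2R)-oxiran-2-yl]methanol
Conditions: Ti(OiPr)4 (cat.), L-(+)-diisopropyl tartrate, t-BuOOH (0.45 equiv), 4 Å MS, CH2Cl2, −20 °C
Reagents that add atoms: tert-butyl hydroperoxide, CC(C)(C)OO
Why: Sharpless kinetic resolution, in which the L-(+)-tartrate catalyst should epoxidise the (R)-alcohol fast and anti (erythro) selectively, so a limiting charge of peroxide delivers the (S)-carbinol centre that becomes oxolane C2, the epoxide carbon being of no consequence because it later becomes a radical.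

Step 15
Reactants: 23 (S)-[3-(benzyloxy)-4-methoxyphenyl][(2R)-oxiran-2-yl]methanol; 20 the cinnamyl bromide
Product: 24 (2S,3R)-2-[4-(benzyloxy)-3-methoxyphenyl]-3-[(benzyloxy)methyl]-6-[(1E)-3-{(S)-[3-(benzyloxy)-4-methoxyphenyl][(2R)-oxiran-2-yl]methoxy}prop-1-en-1-yl]-4-methoxy-2,3-dihydro-1-benzofuran
Conditions: NaH, THF, 0 °C; then 20, n-Bu4NI (cat.), 0 °C → rt
Reagents that add atoms: none
Why: Williamson etherification of the secondary epoxy alkoxide with a reactive allylic bromide, which in an aprotic medium at or below room temperature should outrun Payne rearrangement and leaves the carbinol centre untouched.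

Step 16
Reactants: 24 the epoxy cinnamyl ether
Product: 25 [(2R,3S,4S)-2-[3-(benzyloxy)-4-methoxyphenyl]-4-({(2S,3R)-2-[4-(benzyloxy)-3-methoxyphenyl]-3-[(benzyloxy)methyl]-4-methoxy-2,3-dihydro-1-benzofuran-6-yl}methyl)oxolan-3-yl]methanol
Conditions: Cp2TiCl2 (2.5 equiv), Zn dust, THF, rt, slow addition of 24; then 1 M HCl, 0 °C
Reagents that add atoms: none
Why: Nugent–RajanBabu reductive epoxide opening by Cp2TiCl (trivalent titanium) gives the more substituted β-titanoxy radical, which should close 5-exo-trig onto the styrenyl alkene through a Beckwith–Houk chair with the C2 aryl group pseudo-equatorial (2,3-trans) and the CH2OTi and alkene arms cis (3,4-cis), the benzylic radical then being reduced by a second Cp2TiCl and protonated on work-up, so that oxolane C3 and C4 are set under control of C2.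

Step 17
Reactants: 25 the tribenzyl ether
Product: 26 [(2R,3S,4S)-2-(3-hydroxy-4-methoxyphenyl)-4-{[(2S,3R)-2-(4-hydroxy-3-methoxyphenyl)-3-(hydroxymethyl)-4-methoxy-2,3-dihydro-1-benzofuran-6-yl]methyl}oxolan-3-yl]methanol (CNP0242386.1)
Conditions: H2 (1 atm), 10% Pd/C, EtOAc/MeOH, rt
Reagents that add atoms: none
Why: Hydrogenolysis over palladium removes the two aryl benzyl ethers and the primary benzyl ether, and at room temperature and 1 atm the hindered ring benzylic C–O bonds of the oxolane and the dihydrobenzofuran should survive if the reaction is stopped at full debenzylation.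

**Compound list**

1 | 4-bromo-2,6-difluorobenzaldehyde | O=Cc1c(F)cc(Br)cc1F | starting material
2 | 4-bromo-2-fluoro-6-methoxybenzaldehyde | COc1cc(Br)cc(F)c1C=O | intermediate (not isolated)
3 | 4-bromo-2,6-dimethoxybenzaldehyde | COc1cc(Br)cc(OC)c1C=O | intermediate
4 | 5-bromo-1,3-dimethoxy-2-(2-methoxyethenyl)benzene, E/Z mixture | COC=Cc1c(OC)cc(Br)cc1OC | intermediate
5 | (4-bromo-2,6-dimethoxyphenyl)acetaldehyde | COc1cc(Br)cc(OC)c1CC=O | intermediate
6 | (4-bromo-2,6-dimethoxyphenyl)acetic acid | COc1cc(Br)cc(OC)c1CC(=O)O | intermediate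
7 | (S)-4-benzyl-1,3-oxazolidin-2-one | O=C1N[C@@H](Cc2ccccc2)CO1 | starting material
8 | (4-bromo-2,6-dimethoxyphenyl)acetic pivalic anhydride | COc1cc(Br)cc(OC)c1CC(=O)OC(=O)C(C)(C)C | intermediate (not isolated)
9 | (4S)-4-benzyl-3-[(4-bromo-2,6-dimethoxyphenyl)acetyl]-1,3-oxazolidin-2-one | COc1cc(Br)cc(OC)c1CC(=O)N1C(=O)OC[C@@H]1Cc1ccccc1 | intermediate
10 | 4-(benzyloxy)-3-methoxybenzaldehyde | COc1cc(C=O)ccc1OCc1ccccc1 | starting material
11 | Z-dibutylboron enolate of 9 | CCCCB(CCCC)O/C(=C\c1c(OC)cc(Br)cc1OC)N1C(=O)OC[C@@H]1Cc1ccccc1 | intermediate (not isolated)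
12 | (4S)-4-benzyl-3-[(2S,3S)-3-[4-(benzyloxy)-3-methoxyphenyl]-2-(4-bromo-2,6-dimethoxyphenyl)-3-hydroxypropanoyl]-1,3-oxazolidin-2-one | COc1cc(Br)cc(OC)c1[C@H](C(=O)N1C(=O)OC[C@@H]1Cc1ccccc1)[C@H](O)c1ccc(OCc2ccccc2)c(OC)c1 | intermediate
13 | (1S,2R)-1-[4-(benzyloxy)-3-methoxyphenyl]-2-(4-bromo-2,6-dimethoxyphenyl)propane-1,3-diol | COc1cc(Br)cc(OC)c1[C@H](CO)[C@H](O)c1ccc(OCc2ccccc2)c(OC)c1 | intermediate
14 | [(2R)-3-[4-(benzyloxy)-3-methoxyphenyl]-3-bromo-2-(4-bromo-2,6-dimethoxyphenyl)propoxy]trimethylsilane, both C3 epimers | COc1cc(Br)cc(OC)c1[C@H](CO[Si](C)(C)C)C(Br)c1ccc(OCc2ccccc2)c(OC)c1 | intermediate (not isolated)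
15 | {[(2S,3R)-2-[4-(benzyloxy)-3-methoxyphenyl]-6-bromo-4-methoxy-2,3-dihydro-1-benzofuran-3-yl]methoxy}trimethylsilane | Brc1cc(OC)c2c(c1)O[C@H](c1ccc(OCc3ccccc3)c(OC)c1)[C@H]2CO[Si](C)(C)C | intermediate (not isolated)
16 | [(2S,3R)-2-[4-(benzyloxy)-3-methoxyphenyl]-6-bromo-4-methoxy-2,3-dihydro-1-benzofuran-3-yl]methanol | Brc1cc(OC)c2c(c1)O[C@H](c1ccc(OCc3ccccc3)c(OC)c1)[C@H]2CO | intermediate
17 | (2S,3R)-2-[4-(benzyloxy)-3-methoxyphenyl]-3-[(benzyloxy)methyl]-6-bromo-4-methoxy-2,3-dihydro-1-benzofuran | Brc1cc(OC)c2c(c1)O[C@H](c1ccc(OCc3ccccc3)c(OC)c1)[C@H]2COCc1ccccc1 | intermediate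
18 | methyl (2E)-3-{(2S,3R)-2-[4-(benzyloxy)-3-methoxyphenyl]-3-[(benzyloxy)methyl]-4-methoxy-2,3-dihydro-1-benzofuran-6-yl}prop-2-enoate | COC(=O)/C=C/c1cc(OC)c2c(c1)O[C@H](c1ccc(OCc3ccccc3)c(OC)c1)[C@H]2COCc1ccccc1 | intermediate
19 | (2E)-3-{(2S,3R)-2-[4-(benzyloxy)-3-methoxyphenyl]-3-[(benzyloxy)methyl]-4-methoxy-2,3-dihydro-1-benzofuran-6-yl}prop-2-en-1-ol | OC/C=C/c1cc(OC)c2c(c1)O[C@H](c1ccc(OCc3ccccc3)c(OC)c1)[C@H]2COCc1ccccc1 | intermediate
20 | (2S,3R)-2-[4-(benzyloxy)-3-methoxyphenyl]-3-[(benzyloxy)methyl]-6-[(1E)-3-bromoprop-1-en-1-yl]-4-methoxy-2,3-dihydro-1-benzofuran | BrC/C=C/c1cc(OC)c2c(c1)O[C@H](c1ccc(OCc3ccccc3)c(OC)c1)[C@H]2COCc1ccccc1 | intermediate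
21 | 3-(benzyloxy)-4-methoxybenzaldehyde | COc1ccc(C=O)cc1OCc1ccccc1 | starting material
22 | rac-1-[3-(benzyloxy)-4-methoxyphenyl]prop-2-en-1-ol | C=CC(O)c1ccc(OC)c(OCc2ccccc2)c1 | intermediate
23 | (S)-[3-(benzyloxy)-4-methoxyphenyl][(2R)-oxiran-2-yl]methanol | COc1ccc([C@H](O)[C@H]2CO2)cc1OCc1ccccc1 | intermediate
24 | (2S,3R)-2-[4-(benzyloxy)-3-methoxyphenyl]-3-[(benzyloxy)methyl]-6-[(1E)-3-{(S)-[3-(benzyloxy)-4-methoxyphenyl][(2R)-oxiran-2-yl]methoxy}prop-1-en-1-yl]-4-methoxy-2,3-dihydro-1-benzofuran | COc1ccc([C@H](OC/C=C/c2cc(OC)c3c(c2)O[C@H](c2ccc(OCc4ccccc4)c(OC)c2)[C@H]3COCc2ccccc2)[C@H]2CO2)cc1OCc1ccccc1 | intermediate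
25 | [(2R,3S,4S)-2-[3-(benzyloxy)-4-methoxyphenyl]-4-({(2S,3R)-2-[4-(benzyloxy)-3-methoxyphenyl]-3-[(benzyloxy)methyl]-4-methoxy-2,3-dihydro-1-benzofuran-6-yl}methyl)oxolan-3-yl]methanol | COc1ccc([C@@H]2OC[C@@H](Cc3cc(OC)c4c(c3)O[C@H](c3ccc(OCc5ccccc5)c(OC)c3)[C@H]4COCc3ccccc3)[C@H]2CO)cc1OCc1ccccc1 | intermediate
26 | [(2R,3S,4S)-2-(3-hydroxy-4-methoxyphenyl)-4-{[(2S,3R)-2-(4-hydroxy-3-methoxyphenyl)-3-(hydroxymethyl)-4-methoxy-2,3-dihydro-1-benzofuran-6-yl]methyl}oxolan-3-yl]methanol | COc1ccc([C@@H]2OC[C@@H](Cc3cc(OC)c4c(c3)O[C@H](c3ccc(O)c(OC)c3)[C@H]4CO)[C@H]2CO)cc1O | target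

**Step count and risks**

Total step count: 17. Longest linear sequence: 15 (steps 1–12, then 15–17); steps 13 and 14 make the second fragment.

The three steps most likely to fail, in order of risk:

Step 8. Ionisation of 13 may be followed by loss of the hydroxymethyl carbon as formaldehyde or by elimination to a stilbene faster than the methoxy oxygen captures the cation. The fallback closes the ring at C2–C3 instead, by carbenoid C–H insertion, and sets out from acid 6. BBr3 (1 equiv, CH2Cl2, −78 → 0 °C) should cleave one of the two equivalent methyl ethers, the phenol lactonising to 6-bromo-4-methoxy-1-benzofuran-2(3H)-one F1. K2CO3 in MeOH/DMF with 4-(benzyloxy)-3-methoxybenzyl chloride should open the lactone and trap the phenoxide as methyl (2-{[4-(benzyloxy)-3-methoxyphenyl]methoxy}-4-bromo-6-methoxyphenyl)acetate F2. Diazo transfer (4-acetamidobenzenesulfonyl azide, DBU, MeCN) would give the aryldiazoacetate F3. Dirhodium tetrakis(N-phthaloyl-tert-leucinate), Rh2(PTTL)4, in the enantiomeric form that sets (2S), should insert the carbenoid into the benzylic C–H bond of the ether to give the cis ester F4. NaOMe in MeOH would epimerise C3 to the trans ester F5, and LiBH4 reduction returns the route at alcohol 16.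

Step 16. The radical closure may give poor control of the C3/C4 relationship, or the β-titanoxy radical may be reduced by a second titanium before it cyclises. The fallback builds the oxolane by the lactone, aldol and cyclodehydration sequence and sets out from aryl bromide 17.
- n-BuLi (THF, −78 °C) then DMF would give the C6 carbaldehyde F6.
- Stobbe condensation with dimethyl succinate (NaOMe, MeOH, reflux) would give the (E)-arylidene succinic half-ester F7.
- Hydrogenation with [Rh(cod)2]BF4 and a Me-DuPhos ligand, its enantiomer chosen to deliver the (S) acid, would give the saturated half-ester F8.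
- Reduction of the ester in the potassium carboxylate with Ca(BH4)2, then acidification, would give the (S)-β-substituted γ-butyrolactone F9.
- LDA (THF, −78 °C) and aldehyde 21 would give the trans aldol lactone F10 as carbinol epimers.
- LiAlH4 would give the triol F11.
- Catalytic camphorsulfonic acid in CH2Cl2 would ionise the para-methoxybenzylic alcohol, and the primary hydroxyl on the arm at the benzyl-bearing carbon would close the oxolane with the aryl group trans to C3, returning the route at 25.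

Step 6. Enolisation and addition of the hindered, aryl-stabilised enolate may be slow and the aldolate may revert, costing conversion and configurational purity at the α-carbon. The fallback sets that centre by irreversible alkylation of the same imide and adds the carbinol carbon afterwards, which is allowed because step 8 erases the carbinol configuration; it sets out from imide 9. TiCl4 and i-Pr2NEt (CH2Cl2, 0 °C) followed by benzyl chloromethyl ether should alkylate the chelated Z-enolate anti to the auxiliary benzyl group to give the (2R)-benzyloxymethyl imide F12. LiBH4 would give the alcohol F13, and Dess–Martin periodinane the aldehyde F14, which is used at once at low temperature to avoid enolisation. [4-(Benzyloxy)-3-methoxyphenyl]magnesium bromide (THF, −78 °C) would give the carbinol F15 as a mixture at C1. Me3SiBr under the conditions of step 8 should close F15 directly to benzyl ether 17, where the route is rejoined.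

**Further compounds**

F1 | step 8 | 6-bromo-4-methoxy-1-benzofuran-2(3H)-one | O=C1Cc2c(OC)cc(Br)cc2O1
F2 | step 8 | methyl (2-{[4-(benzyloxy)-3-methoxyphenyl]methoxy}-4-bromo-6-methoxyphenyl)acetate | COC(=O)Cc1c(OC)cc(Br)cc1OCc1ccc(OCc2ccccc2)c(OC)c1
F3 | step 8 | methyl (2-{[4-(benzyloxy)-3-methoxyphenyl]methoxy}-4-bromo-6-methoxyphenyl)(diazo)acetate | COC(=O)C(=[N+]=[N-])c1c(OC)cc(Br)cc1OCc1ccc(OCc2ccccc2)c(OC)c1
F4 | step 8 | methyl (2S,3R)-2-[4-(benzyloxy)-3-methoxyphenyl]-6-bromo-4-methoxy-2,3-dihydro-1-benzofuran-3-carboxylate (cis) | Brc1cc(OC)c2c(c1)O[C@H](c1ccc(OCc3ccccc3)c(OC)c1)[C@@H]2C(=O)OC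
F5 | step 8 | methyl (2S,3S)-2-[4-(benzyloxy)-3-methoxyphenyl]-6-bromo-4-methoxy-2,3-dihydro-1-benzofuran-3-carboxylate (trans) | Brc1cc(OC)c2c(c1)O[C@H](c1ccc(OCc3ccccc3)c(OC)c1)[C@H]2C(=O)OC
F6 | step 16 | (2S,3R)-2-[4-(benzyloxy)-3-methoxyphenyl]-3-[(benzyloxy)methyl]-4-methoxy-2,3-dihydro-1-benzofuran-6-carbaldehyde | O=Cc1cc(OC)c2c(c1)O[C@H](c1ccc(OCc3ccccc3)c(OC)c1)[C@H]2COCc1ccccc1
F7 | step 16 | (3E)-4-{(2S,3R)-2-[4-(benzyloxy)-3-methoxyphenyl]-3-[(benzyloxy)methyl]-4-methoxy-2,3-dihydro-1-benzofuran-6-yl}-3-(methoxycarbonyl)but-3-enoic acid | OC(=O)C/C(=C\c1cc(OC)c2c(c1)O[C@H](c1ccc(OCc3ccccc3)c(OC)c1)[C@H]2COCc1ccccc1)C(=O)OC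
F8 | step 16 | (3S)-4-{(2S,3R)-2-[4-(benzyloxy)-3-methoxyphenyl]-3-[(benzyloxy)methyl]-4-methoxy-2,3-dihydro-1-benzofuran-6-yl}-3-(methoxycarbonyl)butanoic acid | COC(=O)[C@@H](Cc1cc(OC)c2c(c1)O[C@H](c1ccc(OCc3ccccc3)c(OC)c1)[C@H]2COCc1ccccc1)CC(=O)O
F9 | step 16 | (4S)-4-({(2S,3R)-2-[4-(benzyloxy)-3-methoxyphenyl]-3-[(benzyloxy)methyl]-4-methoxy-2,3-dihydro-1-benzofuran-6-yl}methyl)oxolan-2-one | O=C1OC[C@@H](Cc2cc(OC)c3c(c2)O[C@H](c2ccc(OCc4ccccc4)c(OC)c2)[C@H]3COCc2ccccc2)C1
F10 | step 16 | (3R,4S)-3-{[3-(benzyloxy)-4-methoxyphenyl](hydroxy)methyl}-4-({(2S,3R)-2-[4-(benzyloxy)-3-methoxyphenyl]-3-[(benzyloxy)methyl]-4-methoxy-2,3-dihydro-1-benzofuran-6-yl}methyl)oxolan-2-one, carbinol epimers | O=C1OC[C@@H](Cc2cc(OC)c3c(c2)O[C@H](c2ccc(OCc4ccccc4)c(OC)c2)[C@H]3COCc2ccccc2)[C@@H]1C(O)c1ccc(OC)c(OCc2ccccc2)c1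
F11 | step 16 | (2S,3S)-2-{[3-(benzyloxy)-4-methoxyphenyl](hydroxy)methyl}-3-({(2S,3R)-2-[4-(benzyloxy)-3-methoxyphenyl]-3-[(benzyloxy)methyl]-4-methoxy-2,3-dihydro-1-benzofuran-6-yl}methyl)butane-1,4-diol, carbinol epimers | OC[C@@H](Cc1cc(OC)c2c(c1)O[C@H](c1ccc(OCc3ccccc3)c(OC)c1)[C@H]2COCc1ccccc1)[C@@H](CO)C(O)c1ccc(OC)c(OCc2ccccc2)c1
F12 | step 6 | (4S)-4-benzyl-3-[(2R)-3-(benzyloxy)-2-(4-bromo-2,6-dimethoxyphenyl)propanoyl]-1,3-oxazolidin-2-one | COc1cc(Br)cc(OC)c1[C@H](COCc1ccccc1)C(=O)N1C(=O)OC[C@@H]1Cc1ccccc1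
F13 | step 6 | (2S)-3-(benzyloxy)-2-(4-bromo-2,6-dimethoxyphenyl)propan-1-ol | COc1cc(Br)cc(OC)c1[C@H](COCc1ccccc1)CO
F14 | step 6 | (2R)-3-(benzyloxy)-2-(4-bromo-2,6-dimethoxyphenyl)propanal | COc1cc(Br)cc(OC)c1[C@H](COCc1ccccc1)C=O
F15 | step 6 | (2R)-3-(benzyloxy)-1-[4-(benzyloxy)-3-methoxyphenyl]-2-(4-bromo-2,6-dimethoxyphenyl)propan-1-ol, both C1 epimers | COc1cc(Br)cc(OC)c1[C@H](COCc1ccccc1)C(O)c1ccc(OCc2ccccc2)c(OC)c1
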